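I have four flasks to reckon.

    starting material + free catalyst ⇌ catalyst intermediate A (K1 = 400 M⁻¹, k1 = 1.2 × 10⁵ M⁻¹ s⁻¹, Ea1 = 19.0 kJ mol⁻¹, ΔH1 = −45.0 kJ mol⁻¹)
    gas ⇌ partner, rate k2*(csat - [partner]) (k2 = 71 s⁻¹, csat = 0.26 mM)
    partner + catalyst intermediate A → free catalyst + target (k3 = 2.8 × 10⁵ M⁻¹ s⁻¹, Ea3 = 20.0 kJ mol⁻¹)
    second substrate + free catalyst ⇌ catalyst intermediate B (K4 = 1000 M⁻¹, k4 = 24000 M⁻¹ s⁻¹, Ea4 = 9.00 kJ mol⁻¹, ΔH4 = −42.0 kJ mol⁻¹)
    partner + catalyst intermediate B → free catalyst + second product (k5 = 1.2 × 10⁵ M⁻¹ s⁻¹, Ea5 = 35.0 kJ mol⁻¹)
    (constants at 35 °C)

| flask | starting material | second substrate | gas | free catalyst | temperature | time | remark |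
|---|---|---|---|---|---|---|---|
| elm | 5.0 mM | 5.00 mM | 0.26 mM (held) | 25 µM | 35 °C | 10 s | everything together at the start |
| oak | 5.0 mM (fed, over 6.0 s) | 5.00 mM | 0.26 mM (held) | 25 µM |  | 10 s | the addition at 5 °C, then warmed to 35 °C; the feed brings no volume worth counting |
| alder | 5.0 mM | 5.00 mM (fed, over 6.0 s) | 0.26 mM (held) | 25 µM | 35 °C | 10 s | all else is in the flask from the start; the feed brings no volume worth counting |
| birch | 5.0 mM (fed, over 6.0 s) | 5.00 mM | 0.26 mM (held) | 25 µM | 35 °C | 10 s | all else is in the flask from the start; the feed brings no volume worth counting |

- at the start none of partner is dissolved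
- constants are those at 35 °C; use the activation energies and enthalpies for any other temperature

1. which flask leads in amount of target, in percent of the starting material charged ("all alike" within 1.5 percentage points) (elm / oak / alder / birch / all alike)
2. how much target is there at the end, in percent of the starting material charged: elm
3. how much target is there at the end, in percent of the starting material charged: oak
4. how much target is there at the end, in percent of the starting material charged: alder
5. how much target is there at the end, in percent of the starting material charged: birch

I freeze what is fast and keep what is slow, so I sort the time constants. Catalyst intermediate A lasts 2.68 ms before it falls back or goes on. Dissolved partner relaxes in 14.1 ms. Its refill with none dissolved, 18.5 mM s⁻¹, is faster than the 1.82 mM s⁻¹ that the whole catalyst uses when it sits as intermediate A, so I freeze [partner] at 0.26 mM. Catalyst intermediate B lasts 18.1 ms. I reckon these rungs at 35 °C, and I let the intermediates follow the slower substrates.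

Of the intermediate A that forms, a share 0.195 goes on to target. Of intermediate B, a share 0.565 goes on. So starting material falls with the effective constant 23400 M⁻¹ s⁻¹ times [starting material] times [free catalyst], and second substrate with 13600 M⁻¹ s⁻¹. Free catalyst multiplies both falls, so it cancels from their ratio. The competition exponent, the effective constant of second substrate over that of starting material, is 0.579; chemists call it a selectivity factor. With [partner] frozen, no feed running and the temperature steady, the logarithmic fall of second substrate is this exponent times that of starting material.

The slow clock needs the load, the total catalyst over the free catalyst. At the start of elm I reckon it at 4.78. That gives starting material a time constant of 8.16 s, shorter than the run and longer than the lifetime of intermediate B. At that pace I reckon 29.4% of it at the end of elm. The exponent then gives the second substrate, and I reckon the load there at 2.54. Taking the geometric mean of the two loads, 3.49, I expect 81.4% target in elm. My reckoning ends there; I do not integrate the fed flasks or the cold one.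

The forecast names alder as the leader, with 84% in elm, 57% in oak, 88% in alder and 74% in birch. For alder its ground is that “starting material gets the catalyst first”. Its elm figure is higher than mine.

The simulation puts alder ahead, with 83.7% in elm, 56.7% in oak, 87.6% in alder and 73.9% in birch. In elm at 10.0 s, 16.2% of the starting material and 34.3% of the second substrate's own charge stand, so the two logarithmic falls read a ratio of 0.588, close to the exponent of 0.579. In alder, from the end of the feed at 6.00 s to 10.0 s, starting material goes from 30.0% to 12.4% and second substrate from 72.2% to 42.9% of its own charge, a ratio of 0.589.

(All constants stand for no real mixture; no experiment stands behind them.)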